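**Plan**

1. Numbering (daucane): C1 angular-methyl carbon, C4 carbinol carbon, C5 ring-fusion CH, C6 benzoate carbon, C8 methyl-bearing alkene carbon, C10 angelate carbon; ring A is the five-membered ring, ring B the seven-membered ring, β is the face of the C1 methyl.
2. Cuts, in order: the C10 and C6 ester C–O bonds; C9–C10 and C7–C8 (C8 and C9 leave as allene) while C7 and C10 are re-joined; C6–C7 and C4–C5 (two aldol bonds; C4 and C6 come from the alkene of a cyclohexene); the Diels–Alder bonds C1–C5 and C2–C3.
3. Enabling feature: the C6 and C10 oxygens of ring B are 1,5-related across C7–C8–C9 (a de Mayo retron), so ring B is a cyclopentane-1,3-dione (C1, C10, C7, C6, C5) with two carbons inserted into its C7–C10 bond.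
4. Forward: asymmetric Diels–Alder (C1) → ozonolysis/aldol ring contraction to ring A → aldol closure of a temporary five-membered ring → [2+2] of its C10 enol acetate with allene, then retro-aldol expansion to ring B → redox adjustment and two esterifications.
5. Stereochemistry: C1 from the catalyst; C4 by epoxidation on the convex face of the cis-fused bicyclo[3.3.0]octene and reductive opening; C5 by equilibration after ring expansion; C6 by hydride delivery from the C4 hydroxyl; C10 by equatorial attack of a bulky hydride.
6. Helpers put in and removed: enol acetate (steps 10/12), cyclobutane (11/12), saturation at C8–C9 (12/15).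

Key step: step 11

Remark: the antipode of the oxazaborolidinium catalyst in step 2 is taken to be the one that delivers (S)-5.
Remark: the carbinol centers of 6, 10 and 11 and C8 of 17–21 arise as epimer mixtures that converge later; they are left undefined in the SMILES.

**Route**

Step 1
Reactants: 1 3-methylbut-1-yne; 2 ethylene
Product: 3 2-isopropylbuta-1,3-diene
Conditions: second-generation Grubbs catalyst RuCl2(=CHPh)(PCy3)(H2IMes) (cat.), ethylene (1 atm), CH2Cl2, rt
Reagents that add atoms: none
Why: Enyne cross-metathesis of a terminal alkyne with ethylene places a methylene on each alkyne carbon and should give the 2-substituted 1,3-diene directly, to be used as a solution.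

Step 2
Reactants: 3 2-isopropylbuta-1,3-diene; 4 methacrolein
Product: 5 (S)-4-isopropyl-1-methylcyclohex-3-ene-1-carbaldehyde
Conditions: (S)-3,3-diphenyl-1-(o-tolyl)tetrahydropyrrolo[1,2-c][1,3,2]oxazaborole·Tf2NH (10 mol%), CH2Cl2, −78 °C
Reagents that add atoms: none
Why: The Lewis-acid-catalysed Diels–Alder reaction of a 2-substituted diene with an α-substituted enal should give the 1,4-adduct, and the chiral oxazaborolidinium ion bound to the s-trans enal shields one enal face, so the quaternary C1 stereocenter is set by the catalyst.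

Step 3
Reactants: 5 (S)-4-isopropyl-1-methylcyclohex-3-ene-1-carbaldehyde
Product: 6 1-[(1S)-4-isopropyl-1-methylcyclohex-3-en-1-yl]ethan-1-ol
Conditions: MeMgBr, THF, −78 to 0 °C; aq NH4Cl
Reagents that add atoms: methylmagnesium bromide, C[Mg]Br
Why: Grignard addition to the neopentyl aldehyde brings in the carbon that becomes C7, and the new carbinol center is removed in step 4.

Step 4
Reactants: 6 1-[(1S)-4-isopropyl-1-methylcyclohex-3-en-1-yl]ethan-1-ol
Product: 7 1-[(1S)-4-isopropyl-1-methylcyclohex-3-en-1-yl]ethan-1-one
Conditions: Dess–Martin periodinane, NaHCO3, CH2Cl2, rt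
Reagents that add atoms: none
Why: Dess–Martin oxidation of the secondary alcohol should give the methyl ketone without touching the trisubstituted alkene.

Step 5
Reactants: 7 1-[(1S)-4-isopropyl-1-methylcyclohex-3-en-1-yl]ethan-1-one
Product: 9 (5S)-5-acetyl-2-isopropyl-5-methylcyclopent-1-ene-1-carbaldehyde, via keto aldehyde 8 (not isolated)
Conditions: O3, CH2Cl2/MeOH, −78 °C; Me2S; then piperidine (cat.), AcOH (cat.), toluene, 80 °C
Reagents that add atoms: ozone, [O-][O+]=O
Why: Ozonolysis cleaves the only alkene to a 6-oxo aldehyde, and under piperidinium acetate the aldehyde enamine should attack the isopropyl ketone and dehydrate (enamine-mediated intramolecular aldol condensation, the known contraction of 1-substituted cyclohexenes to cyclopentene-1-carbaldehydes), the hindered acetyl group being a poor enamine donor.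

Step 6
Reactants: 9 (5S)-5-acetyl-2-isopropyl-5-methylcyclopent-1-ene-1-carbaldehyde
Product: 10 (6aS)-3-hydroxy-4-isopropyl-6a-methyl-3,5,6,6a-tetrahydropentalen-1(2H)-one
Conditions: LiN(SiMe3)2, THF, −78 °C; aq NH4Cl
Reagents that add atoms: none
Why: Kinetic deprotonation of the methyl ketone and 5-exo intramolecular aldol addition to the enal carbonyl should close the temporary five-membered ring (C1, C10, C7, C6, C5) without dehydration, and both C6 carbinol epimers are usable because this center becomes a ketone in step 8.

Step 7
Reactants: 10 (6aS)-3-hydroxy-4-isopropyl-6a-methyl-3,5,6,6a-tetrahydropentalen-1(2H)-one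
Product: 11 3a,4-epoxy-3-hydroxy-4-isopropyl-6a-methylhexahydropentalen-1(2H)-one (oxirane oxygen syn to the 6a-methyl)
Conditions: mCPBA, NaHCO3, CH2Cl2, 0 °C
Reagents that add atoms: mCPBA, O=C(OO)c1cccc(Cl)c1
Why: Peracid epoxidation of the electron-rich tetrasubstituted alkene should occur on the convex face, syn to the C1 methyl, because an oxirane at the ring-fusion carbon C5 is only accommodated in a cis-fused bicyclo[3.3.0]octane, and this places the C4 oxygen on the β-face.

Step 8
Reactants: 11 3a,4-epoxy-3-hydroxy-4-isopropyl-6a-methylhexahydropentalen-1(2H)-one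
Product: 12 3a,4-epoxy-4-isopropyl-6a-methyltetrahydropentalene-1,3(2H,3aH)-dione
Conditions: Dess–Martin periodinane, NaHCO3, CH2Cl2, rt
Reagents that add atoms: none
Why: Dess–Martin oxidation of the secondary epoxy alcohol should give the α,β-epoxy ketone needed for reductive opening.

Step 9
Reactants: 12 3a,4-epoxy-4-isopropyl-6a-methyltetrahydropentalene-1,3(2H,3aH)-dione
Product: 13 (3aS,4R,6aS)-4-hydroxy-4-isopropyl-6a-methyltetrahydropentalene-1,3(2H,3aH)-dione
Conditions: SmI2 (2.2 equiv), THF/MeOH, −78 °C
Reagents that add atoms: none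
Why: Single-electron reduction of the α,β-epoxy ketone by SmI2 cleaves the C5–O bond (reductive epoxy ketone opening), the samarium enolate is protonated on the only face that keeps the cis ring fusion, and the tertiary C4 alcohol keeps its configuration.

Step 10
Reactants: 13 (3aS,4R,6aS)-4-hydroxy-4-isopropyl-6a-methyltetrahydropentalene-1,3(2H,3aH)-dione
Product: 14 (3aS,4R,6aS)-4-hydroxy-4-isopropyl-6a-methyl-3-oxo-3,3a,4,5,6,6a-hexahydropentalen-1-yl acetate
Conditions: Ac2O (1.1 equiv), Et3N, CH2Cl2, 0 °C
Reagents that add atoms: acetic anhydride, CC(=O)OC(C)=O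
Why: O-Acetylation of the vinylogous acid gives the β-acetoxy enone chromophore of a de Mayo reaction and should favour the C10 oxygen, because the C6 oxygen is flanked by the fully substituted C4 with its concave isopropyl group; the regioisomeric enol acetate would lead to the same 1,5-dione after step 12.

Step 11
Reactants: 14 (3aS,4R,6aS)-4-hydroxy-4-isopropyl-6a-methyl-3-oxo-3,3a,4,5,6,6a-hexahydropentalen-1-yl acetate; 15 allene
Product: 16 8-hydroxy-8-isopropyl-1-methyl-4-methylidene-6-oxotricyclo[5.3.0.0(2,5)]decan-2-yl acetate (cyclobutane cis-fused on the convex face)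
Conditions: hν (Pyrex, λ > 300 nm), allene (excess), THF, −78 °C
Reagents that add atoms: none
Why: Excitation of the β-acetoxy enone (C6=O, C7=C10–OAc) gives its triplet, which adds to allene through a 1,4-biradical and closes a cyclobutane ([2+2] photocycloaddition, the first half of a de Mayo reaction; the retro-aldol half follows in step 12). The closest known reaction type is the photocycloaddition of allene to cyclic enones and to enol esters of cyclic 1,3-diones, which is head-to-head: the central allene carbon bonds to the α-carbon C7 and a terminal CH2 to the oxygen-bearing C10, so C8 carries the exocyclic methylene that becomes the C8 methyl. The only ring closed is the four-membered ring (C10, C9, C8, C7), by an intermolecular two-bond [2+2] closure that is necessarily cis-fused to the five-membered ring. The new centers at C10 and C7 are set by approach of allene to the convex face of the cis-bicyclo[3.3.0]octane (the concave face is blocked by ring A and its isopropyl group), and both are erased in step 12 when C10 becomes a carbonyl and C7 a methylene. The selectivity needed is regiochemical: the enol acetate fixes the chromophore so that C10 and not C6 is the oxygen-bearing alkene carbon, the head-to-head preference of allene puts the methyl-bearing carbon next to C7, and the free tertiary alcohol and saturated ring A do not absorb above 300 nm.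

Step 12
Reactants: 16 8-hydroxy-8-isopropyl-1-methyl-4-methylidene-6-oxotricyclo[5.3.0.0(2,5)]decan-2-yl acetate
Product: 19 4β-hydroxy-5α-daucane-6,10-dione (trans-fused), via hydrogenated photoadduct 17 (not isolated), via cis-fused dione 18 (not isolated)
Conditions: H2 (1 atm), Pd/C, EtOAc, rt; filter; then K2CO3 (0.3 equiv), MeOH, rt
Reagents that add atoms: none
Why: Hydrogenation of the exocyclic alkene (which would otherwise migrate into conjugation with either ketone) is followed by methanolysis of the tertiary acetate, strain-driven retro-aldol cleavage of the C7–C10 bond (second half of the de Mayo reaction) and base equilibration at C5, which should favour the trans fusion because it takes C6 off the face shared with the isopropyl group and allows an O–H···O=C6 hydrogen bond.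

Step 13
Reactants: 19 4β-hydroxy-5α-daucane-6,10-dione
Product: 20 4β,6α-dihydroxy-5α-daucan-10-one
Conditions: Me4NBH(OAc)3, MeCN/AcOH (1:1), −30 °C
Reagents that add atoms: none
Why: In this Evans–Saksena reduction, ligand exchange at the C4 hydroxyl and intramolecular hydride delivery to the β-face of the C6 ketone through a six-membered transition state should give the 6α-alcohol and leave the remote C10 ketone untouched.

Step 14
Reactants: 20 4β,6α-dihydroxy-5α-daucan-10-one
Product: 21 6α-benzoyloxy-4β-hydroxy-5α-daucan-10-one
Conditions: BzCl, pyridine, DMAP (cat.), CH2Cl2, 0 °C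
Reagents that add atoms: benzoyl chloride, O=C(Cl)c1ccccc1
Why: Acylation of the secondary C6 alcohol with benzoyl chloride should be selective over the hindered tertiary C4 alcohol.

Step 15
Reactants: 21 6α-benzoyloxy-4β-hydroxy-5α-daucan-10-one
Product: 22 6α-benzoyloxy-4β-hydroxy-5α-dauc-8-en-10-one
Conditions: IBX (1.5 equiv), DMSO/toluene, 70 °C
Reagents that add atoms: none
Why: IBX-mediated α,β-dehydrogenation of the ketone can only proceed toward C9 (C1 is quaternary) and should regenerate the C8=C9 alkene as the β-methyl enone.

Step 16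
Reactants: 22 6α-benzoyloxy-4β-hydroxy-5α-dauc-8-en-10-one
Product: 23 6α-benzoyloxy-5α-dauc-8-ene-4β,10α-diol
Conditions: LiBH(s-Bu)3 (2.2 equiv), THF, −78 °C; aq NH4Cl
Reagents that add atoms: none
Why: 1,2-Reduction of the β,β-disubstituted enone by the bulky trialkylborohydride along the equatorial trajectory (the axial α-face approach is screened by the axial hydrogens at C5 and C7) should give the pseudoaxial 10α-alcohol, as in reductions of ketones flanked by a quaternary carbon bearing an axial methyl.

Step 17
Reactants: 23 6α-benzoyloxy-5α-dauc-8-ene-4β,10α-diol; 24 angelic acid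
Product: 26 10α-angeloyloxy-6α-benzoyloxy-5α-dauc-8-en-4β-ol (target), via mixed anhydride 25 (not isolated)
Conditions: 24, 2,4,6-trichlorobenzoyl chloride, Et3N, toluene, rt; then 23, toluene, 80 °C
Reagents that add atoms: none
Why: Yamaguchi esterification through the mixed anhydride, run without a nucleophilic catalyst to avoid Z-to-E isomerisation of the angeloyl group, should acylate the secondary C10 alcohol in preference to the tertiary C4 alcohol.

**Compound list**

1 | 3-methylbut-1-yne | CC(C)C#C | starting material
2 | ethylene | C=C | starting material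
3 | 2-isopropylbuta-1,3-diene | C=CC(=C)C(C)C | intermediate
4 | methacrolein | CC(=C)C=O | starting material
5 | (S)-4-isopropyl-1-methylcyclohex-3-ene-1-carbaldehyde | O=C[C@]1(C)CC=C(C(C)C)CC1 | intermediate
6 | 1-[(1S)-4-isopropyl-1-methylcyclohex-3-en-1-yl]ethan-1-ol (carbinol epimers) | CC(O)[C@]1(C)CC=C(C(C)C)CC1 | intermediate
7 | 1-[(1S)-4-isopropyl-1-methylcyclohex-3-en-1-yl]ethan-1-one | CC(=O)[C@]1(C)CC=C(C(C)C)CC1 | intermediate
8 | (S)-3-acetyl-3,7-dimethyl-6-oxooctanal (keto aldehyde) | O=CC[C@@](C)(C(C)=O)CCC(=O)C(C)C | intermediate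
9 | (5S)-5-acetyl-2-isopropyl-5-methylcyclopent-1-ene-1-carbaldehyde | O=CC1=C(C(C)C)CC[C@]1(C)C(C)=O | intermediate
10 | (6aS)-3-hydroxy-4-isopropyl-6a-methyl-3,5,6,6a-tetrahydropentalen-1(2H)-one (C3 epimers) | O=C1CC(O)C2=C(C(C)C)CC[C@]12C | intermediate
11 | 3a,4-epoxy-3-hydroxy-4-isopropyl-6a-methylhexahydropentalen-1(2H)-one, oxirane oxygen syn to the 6a-methyl (C3 epimers) | O=C1CC(O)[C@]2(O3)[C@]3(C(C)C)CC[C@]12C | intermediate
12 | 3a,4-epoxy-4-isopropyl-6a-methyltetrahydropentalene-1,3(2H,3aH)-dione, oxirane oxygen syn to the 6a-methyl | O=C1CC(=O)[C@]2(O3)[C@]3(C(C)C)CC[C@]12C | intermediate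
13 | (3aS,4R,6aS)-4-hydroxy-4-isopropyl-6a-methyltetrahydropentalene-1,3(2H,3aH)-dione (cis-fused; 3a-H, 4-OH and 6a-methyl on the convex face) | O=C1CC(=O)[C@@H]2[C@](O)(C(C)C)CC[C@]12C | intermediate
14 | (3aS,4R,6aS)-4-hydroxy-4-isopropyl-6a-methyl-3-oxo-3,3a,4,5,6,6a-hexahydropentalen-1-yl acetate (C10 enol acetate) | CC(=O)OC1=CC(=O)[C@@H]2[C@](O)(C(C)C)CC[C@]12C | intermediate
15 | allene (propa-1,2-diene) | C=C=C | starting material
16 | 8-hydroxy-8-isopropyl-1-methyl-4-methylidene-6-oxotricyclo[5.3.0.0(2,5)]decan-2-yl acetate (photoadduct; cyclobutane cis-fused on the convex face) | CC(=O)O[C@]12CC(=C)[C@H]1C(=O)[C@@H]3[C@](O)(C(C)C)CC[C@]23C | intermediate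
17 | 8-hydroxy-8-isopropyl-1,4-dimethyl-6-oxotricyclo[5.3.0.0(2,5)]decan-2-yl acetate (hydrogenated photoadduct; C4 epimers) | CC(=O)O[C@]12CC(C)[C@H]1C(=O)[C@@H]3[C@](O)(C(C)C)CC[C@]23C | intermediate
18 | cis-fused (5β-H) 4β-hydroxydaucane-6,10-dione (C8 epimers) | O=C1CC(C)CC(=O)[C@@H]2[C@](O)(C(C)C)CC[C@]12C | intermediate
19 | 4β-hydroxy-5α-daucane-6,10-dione (trans-fused; C8 epimers) | O=C1CC(C)CC(=O)[C@H]2[C@](O)(C(C)C)CC[C@]12C | intermediate
20 | 4β,6α-dihydroxy-5α-daucan-10-one (C8 epimers) | O=C1CC(C)C[C@H](O)[C@H]2[C@](O)(C(C)C)CC[C@]12C | intermediate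
21 | 6α-benzoyloxy-4β-hydroxy-5α-daucan-10-one (C8 epimers) | O=C1CC(C)C[C@H](OC(=O)c3ccccc3)[C@H]2[C@](O)(C(C)C)CC[C@]12C | intermediate
22 | 6α-benzoyloxy-4β-hydroxy-5α-dauc-8-en-10-one | O=C1C=C(C)C[C@H](OC(=O)c3ccccc3)[C@H]2[C@](O)(C(C)C)CC[C@]12C | intermediate
23 | 6α-benzoyloxy-5α-dauc-8-ene-4β,10α-diol | O[C@@H]1C=C(C)C[C@H](OC(=O)c3ccccc3)[C@H]2[C@](O)(C(C)C)CC[C@]12C | intermediate
24 | angelic acid, (Z)-2-methylbut-2-enoic acid | C/C=C(/C)C(=O)O | starting material
25 | angelic 2,4,6-trichlorobenzoic anhydride (mixed anhydride) | C/C=C(/C)C(=O)OC(=O)c1c(Cl)cc(Cl)cc1Cl | intermediate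
26 | 10α-angeloyloxy-6α-benzoyloxy-5α-dauc-8-en-4β-ol (1S,4R,5S,6S,10R) | C/C=C(/C)C(=O)O[C@@H]1C=C(C)C[C@H](OC(=O)c2ccccc2)[C@@H]2[C@]1(C)CC[C@@]2(O)C(C)C | target

**Step count and risks**

Total step count: 17. Longest linear sequence: 17 steps (from 3-methylbut-1-yne and ethylene; the route is fully linear).

The three steps most likely to fail:

Step 12 may fail through incomplete or reversed equilibration at C5, or through base-induced retro-aldol or dehydration at the C4–C5 β-hydroxy ketone. The fallback replaces thermodynamic by kinetic control. It sets out from cis-fused dione 18, obtained by stopping the K2CO3 treatment early. TMSOTf/Et3N (CH2Cl2, 0 °C) should give the 6,10-bis(trimethylsilyloxy)-4β-(trimethylsilyloxy)dauca-5,9-diene F1. Treatment with HF·pyridine (THF, −78 °C) should then protonate C5 kinetically from the α-face, anti to the β C1 methyl and the β C4 siloxy group, and remove all three silyl groups. The route is rejoined at compound 19.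

Step 16 may fail through poor facial selectivity (axial hydride attack on the α-face giving the 10β-alcohol) or conjugate reduction. The fallback sets out from enone 22. Luche reduction (NaBH4, CeCl3·7H2O, MeOH, −78 °C) should give 6α-benzoyloxy-5α-dauc-8-ene-4β,10β-diol F2 by axial attack. Mitsunobu esterification with angelic acid 24 (PPh3, DIAD, toluene, 0 °C) then inverts C10 and installs the ester, rejoining the route at the target 26.

Step 17 may fail through sluggish acylation of the hindered alcohol next to the quaternary C1, accompanied by isomerisation of the angeloyl unit to the tigloyl unit. The fallback builds the Z-alkene on the ester. It sets out from diol 23, which is acylated with 2-[bis(2,2,2-trifluoroethoxy)phosphoryl]propanoic acid (DCC, DMAP, CH2Cl2) to give the 10α-phosphonopropanoate F3. Still–Gennari olefination with acetaldehyde (KN(SiMe3)2, 18-crown-6, THF, −78 °C) should then give the Z-2-methylbut-2-enoate, rejoining the route at the target 26.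

Further compounds
F1 | step 12 | 6,10-bis(trimethylsilyloxy)-4β-(trimethylsilyloxy)dauca-5,9-diene (C8 epimers) | C[Si](C)(C)OC1=CC(C)CC(O[Si](C)(C)C)=C2[C@](O[Si](C)(C)C)(C(C)C)CC[C@]12C
F2 | step 16 | 6α-benzoyloxy-5α-dauc-8-ene-4β,10β-diol | O[C@H]1C=C(C)C[C@H](OC(=O)c3ccccc3)[C@H]2[C@](O)(C(C)C)CC[C@]12C
F3 | step 17 | 6α-benzoyloxy-10α-{2-[bis(2,2,2-trifluoroethoxy)phosphoryl]propanoyloxy}-5α-dauc-8-en-4β-ol | CC(P(=O)(OCC(F)(F)F)OCC(F)(F)F)C(=O)O[C@@H]1C=C(C)C[C@H](OC(=O)c3ccccc3)[C@H]2[C@](O)(C(C)C)CC[C@]12C
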